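The leftover of incoming ligand comes first. Summer charges incoming ligand and starting complex in the ratio 1.80, here called the ligand ratio: incoming ligand charged per starting complex charged, which, at one ligand per exchange, caps the first exchange at that ratio times the complex charged. Once each starting complex has taken one ligand, 44.4 % of the incoming ligand stays over.

| flask | starting complex | incoming ligand | leaving ligand | remark | time |
|---|---|---|---|---|---|
| Thursday's | 0.50 M | 0.90 M | 0.51 M | run made earlier |  |
| Tuesday's | 0.50 M | 0.90 M | 0.65 M | run made earlier |  |
| Wednesday's | 0.50 M | 0.90 M | 0.52 M | run made earlier |  |
| summer | 0.50 M | 0.900 M | 0.500 M |  | 80 min |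
| noon | 0.50 M | 0.900 M | 0.600 M |  | 80 min |
| dawn | 0.50 M | 0.900 M | 0.720 M |  | 80 min |

| run | time / min | starting complex / % | complex with three exchanged / % | complex with two exchanged / % | complex with one exchanged / % |
|---|---|---|---|---|---|
| Thursday's | 8.00 | 63 | 3 | 0 | 35 |
| Thursday's | 20.0 | 39 | 3 | 3 | 62 |
| Thursday's | 40.0 | 20 | 0 | 1 | 84 |
| Thursday's | 60.0 | 11 | 0 | 0 | 87 |
| Thursday's | 80.0 | 3 | 1 | 3 | 93 |
| Tuesday's | 15.0 | 46 | 1 | 3 | 54 |
| Tuesday's | 30.0 | 26 | 2 | 3 | 73 |
| Tuesday's | 50.0 | 15 | 0 | 0 | 85 |
| Tuesday's | 60.0 | 10 | 0 | 1 | 90 |
| Tuesday's | 80.0 | 6 | 0 | 0 | 91 |
| Wednesday's | 8.00 | 66 | 2 | 0 | 32 |
| Wednesday's | 20.0 | 44 | 0 | 0 | 58 |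
| Wednesday's | 40.0 | 23 | 0 | 1 | 82 |
| Wednesday's | 60.0 | 11 | 0 | 1 | 89 |
| Wednesday's | 80.0 | 11 | 0 | 0 | 91 |

(each reading ± 2 percentage points)

- for complex with one exchanged the crystals are counted in
- as a solid, counted per litre of solution: crystals
- the earlier runs were read with a standard deviation of 2 percentage points
- steps under discussion: starting complex + incoming ligand <-> leaving ligand + complex with one exchanged; complex with one exchanged + incoming ligand <-> leaving ligand + complex with two exchanged; crystals <-> complex with one exchanged; complex with two exchanged + incoming ligand <-> leaving ligand + complex with three exchanged

- which of these there is most of at the end, counted by the starting complex in it, summer (complex with one exchanged / complex with three exchanged / starting complex / complex with two exchanged)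
- which of these there is most of at the end, counted by the starting complex in it, noon (complex with one exchanged / complex with three exchanged / starting complex / complex with two exchanged)
- which of these there is most of at the end, counted by the starting complex in it, dawn (complex with one exchanged / complex with three exchanged / starting complex / complex with two exchanged)
- final amount of the leader among these, as a percentage of the starting complex charged, in summer
- final amount of the leader among these, as a percentage of the starting complex charged, in noon
- final amount of the leader among these, as a percentage of the starting complex charged, in dawn

The bench rule for a reagent in excess is pseudo-first-order decay. Its constant is the logarithm of charged over remaining starting complex, divided by time. Thursday's run gives 0.0578 /min from the reading at 8.00 min but 0.0402 /min from the one at 40.0 min. The early constant carried to 80 min leaves 0.985 %, while the readings there are 3 % in Thursday's run, 6 % in Tuesday's and 11 % in Wednesday's. The border of the rule is the ligand ratio: a constant needs incoming ligand to stay near its charge, and at 1.80 it heads for the leftover above, so the rate per starting complex sinks as the run goes on.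

The second-order law keeps that drift. For a step first order in starting complex and in incoming ligand, using one ligand per exchange and with no way back, the quotient of incoming ligand present over starting complex present, divided by the ligand ratio, has a logarithm that grows linearly with time. Thursday's reading at 40.0 min puts this quotient at 2.78, so the law puts it at 7.72 at 80 min. For summer, charged alike in starting complex and incoming ligand, that reckons to 6.21 % starting complex, with the scatter of one reading in it. Complex with two exchanged and complex with three exchanged read no higher than 3 %, against a scatter of 2 percentage points, so complex with one exchanged, reckoned as holding the reacted complex, leads with about 93.8 %. Leaving ligand shows no effect beyond the scatter at 60.0 min: 11 % starting complex at 0.51 M in Thursday's run, 10 % at 0.65 M in Tuesday's. The same figure therefore stands for noon, and for dawn by extrapolation.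

The forecast names complex with one exchanged in each flask, with 92 % for summer, 92 % for noon and 91 % for dawn, the last between 85 % and 95 % because “Slightly more reversal is possible”.

The flasks give complex with one exchanged as leader, with 93.2 % in summer, 93.2 % at noon and 93.2 % at dawn; summer keeps 6.16 % starting complex.

    starting complex + incoming ligand ⇌ leaving ligand + complex with one exchanged (K = 5.74, k = 0.00111 /M/s)
    complex with one exchanged + incoming ligand ⇌ leaving ligand + complex with two exchanged (K = 0.849, k = 6.17 × 10⁻⁴ /M/s)
    crystals ⇌ complex with one exchanged, rate k3*(cs3 - [complex with one exchanged]) while solid is left; crystals form when [complex with one exchanged] > cs3 (solubility = 5.80 mM, k = 0.0341 /s)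
    complex with two exchanged + incoming ligand ⇌ leaving ligand + complex with three exchanged (K = 0.400, k = 5.75 × 10⁻⁵ /M/s)

In summer the first exchange, forward rates taken, uses incoming ligand 41 times as fast as the second at 12.6 min. That ratio drifts down to 8.9 at 80.0 min, lower but still in favour of the first, and with a cap of 180 % of the complex charged summer keeps 47 % of its incoming ligand. In a neighbour of summer charged with 2.0 M starting complex, its other charges and the time held, the cap falls to 45.0 % of the complex charged, which makes incoming ligand the limiting reagent. That neighbour gives 44.8 % complex with one exchanged and 55.2 % starting complex, with 0.34 % of its incoming ligand left.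

(All runs stem from a simulated flask for an exercise; noise was put on by code.)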